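common to all: partner 0.375 M

|  | starting material | remark | time |
|---|---|---|---|
| Tuesday's | 0.12 M | run made earlier |  |
| Monday's | 0.50 M | run made earlier |  |
| flask | 0.25 M |  | 25 min |

- Tuesday's (time / min: target / %, starting material / %): 0.500: 11, 38; 2.00: 21, 3; 8.00: 11, 3; 25.0: 0, 4
- Monday's (time / min: target / %, starting material / %): 0.500: 2, 52; 2.00: 4, 42; 8.00: 3, 43; 25.0: 0, 37

(standard deviation of a reading: 2 percentage points)

1. the best time, 25 min at the latest, for target
2. the amount of target, in percent of the starting material charged, at that time



1. Time first: over the first 0.500 min starting material falls in both runs, at a pace that I take as k·c(starting material)·c(partner), but c(partner) was never read. Monday's starting material reads 42 % at 2.00 min and 43 % at 8.00 min, which I read as a stall. Taking that stall as c(partner) reaching zero, I get 1.32 for the partner cost w, the moles of partner used per mole of starting material used.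

2. First way to k: I replace c(partner) by its mean over that interval. Tuesday gives 5.94 /M/min and Monday 6.02 /M/min.

3. Second way: I integrate the rate law with c(partner) = c(partner, charged) − w·(starting material used). With 0.217 M and −0.283 M as charged partner minus w times charged starting material, Tuesday gives 6.13 /M/min and Monday 8.43 /M/min.

4. The ways part on Monday, and the mean is what cheats there: by w, Monday's c(partner) falls from 0.375 M to 0.0592 M at 0.500 min, lower than Tuesday's reckoned 0.277 M. That small remainder also makes Monday's integrated value shaky, so I keep Tuesday's.

5. For this flask, w gives an estimated 0.0461 M of partner over at full conversion, so I take starting material as the limiting reagent. At 2.00 min, where Tuesday's target reads higher than at its other times, I reckon 13.9 % starting material left in this flask.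

The forecast gives 11 % at 2 min, reasoning that “The peak absolute target is similar in both runs”. The flask gives 16.8 % at 2.31 min.

    starting material + partner → intermediate A (k = 0.106 /M/s)
    partner + intermediate A → side product A (k = 0.215 /M/s)
    intermediate A → intermediate B (k = 0.130 /s)
    intermediate B → side product B (k = 0.00605 /s)
    partner + intermediate B → target (k = 0.132 /M/s)
    intermediate A → decomposed reagent (k = 0.155 /s)
    target → over-reaction product A (k = 1.67 × 10⁻⁴ /s)
    target → over-reaction product B (k = 0.00285 /s)

For this flask at 2.31 min, my reckoning gives 11.8 % starting material, and the flask holds 12.2 %. For the neighbour charged with 0.15 M of partner, w reckons 54.4 % of the starting material left once the partner is used up, and at 25.0 min that flask holds 48.7 % with 0 % of its partner left. In this flask at 25.0 min, target is made more slowly than it is used up, each step taken net, at 0.0545 of that rate. Target then stands at 0.474 %.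

The data are calculated from invented constants; noise was put on by code.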